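**Retrosynthetic overview**

1. Target 21 comes from hexabenzyl ether 20, and 20 from diketone 19. One NaBH4 reduction sets C3 of unit B (hydride anti to the pseudo-axial C4 aryl) and C4 of unit A. The C3 carbonyl of unit B is unmasked from a nitro group by a Nef reaction.
2. The interflavanyl bond C4(unit B)–C6(unit A) comes from a rhodium-catalysed conjugate addition of unit A boronate 16 to 3-nitro-2H-chromene 6, in which C4 is the β-carbon of the nitroalkene.
3. Ring C of unit B comes from salicylaldehyde 2 and nitrostyrene 3: O1–C2 by reversible oxa-Michael addition, then ring closure by the C3–C4 bond (intramolecular Henry reaction) and dehydration. The enabling feature is that on ring A of unit B the ether oxygen O1 (on C8a) and C4 (on C4a) are ortho, and that C3 carries an oxygen, for which the nitro group stands in.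
4. Unit A comes from gallacetophenone via chalcone 12, Juliá–Colonna epoxide 13 and (2R,3R)-dihydroflavonol 15 (ring C of unit A closed by O1–C2), then boronate 16.
5. Order of ring formation: ring C of unit B (step 2), ring C of unit A (step 8); the units are joined in step 10. Stereochemical relay in unit B: C2 (step 2) → C4 (step 10) → C3 (step 12).

Key step: step 2

Remark: 3 and 11 are taken as commercial. The sense of induction of the catalyst in step 2 must be confirmed (the quinidine-derived pseudo-enantiomer is used if needed), and any minor enantiomer of 6 is removed as a diastereomer after step 10. The descriptor at C4 of unit B is S in the benzyl ethers 17, 19 and 20 but R in 21 for the same spatial arrangement (CIP priority change on debenzylation).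

**Route**

Step 1
Reactants: 1 2,3,4-trihydroxybenzaldehyde
Product: 2 3,4-bis(benzyloxy)-2-hydroxybenzaldehyde
Conditions: BnBr (2.1 equiv), K2CO3 (2 equiv), DMF, rt
Reagents that add atoms: benzyl bromide, BrCc1ccccc1
Why: Williamson ether synthesis in which the 2-OH, hydrogen-bonded to the formyl group and the least reactive of the three phenols, should stay free while the 4- and 3-OH are benzylated.

Step 2
Reactants: 2 3,4-bis(benzyloxy)-2-hydroxybenzaldehyde; 3 (E)-1-(benzyloxy)-4-(2-nitroethenyl)benzene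
Product: 6 (S)-7,8-bis(benzyloxy)-2-[4-(benzyloxy)phenyl]-3-nitro-2H-chromene, via oxa-Michael adduct 4 (not isolated), via nitroaldol 5 (not isolated)
Conditions: quinine-derived 9-amino(9-deoxy)epi-cinchona 3,5-bis(trifluoromethyl)phenyl thiourea (10 mol %), PhCO2H (10 mol %), toluene, 4 Å MS, rt to 40 °C
Reagents that add atoms: none
Why: The bifunctional amine–thiourea deprotonates the phenol of 2 and binds nitroalkene 3, O1 adds reversibly to the aryl-bearing β-carbon (the later C2) to give 4, the nitronate carbon C3 of 4 then attacks the ortho formyl carbon C4 in an intramolecular Henry reaction to give 5, and E1cB loss of water gives 6. The closest known reaction type is the organocatalytic tandem oxa-Michael–Henry–dehydration of salicylaldehydes with β-nitrostyrenes to 2-aryl-3-nitro-2H-chromenes. Ring C of unit B is the only ring closed, in 6-exo-trig mode by the C3–C4 bond. C2 is the only stereocentre that survives and is controlled by the catalyst: as the oxa-Michael step is reversible, the enantiomers of 4 interconvert and the matched one should cyclise faster in the chiral hydrogen-bond/ion-pair pocket (dynamic kinetic selection), while all C3/C4 epimers of 5 converge on the same alkene. The step needs O-attack of the phenolate on the nitroalkene β-carbon (2-aryl, not 3-aryl, connectivity) and C-attack of the nitronate on the aldehyde, which the polarity of 3 and the ortho placement of OH and non-enolisable CHO in 2 secure (only a six-membered closure is possible). The nitro group is kept on purpose: it made C3 nucleophilic for the closure, makes C4 an acceptor for unit A in step 10 and becomes the C3 oxygen in steps 11 and 12.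

Step 3
Reactants: 7 1-(2,3,4-trihydroxyphenyl)ethanone (gallacetophenone)
Product: 8 1-[3,4-bis(benzyloxy)-2-hydroxyphenyl]ethanone
Conditions: BnBr (2.1 equiv), K2CO3 (2 equiv), DMF, rt
Reagents that add atoms: benzyl bromide, BrCc1ccccc1
Why: Williamson ether synthesis that should leave the 2-OH, chelated to the acetyl group, untouched.

Step 4
Reactants: 8 1-[3,4-bis(benzyloxy)-2-hydroxyphenyl]ethanone
Product: 9 1-[3,4-bis(benzyloxy)-5-bromo-2-hydroxyphenyl]ethanone
Conditions: NBS, MeCN, 0 °C, dark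
Reagents that add atoms: N-bromosuccinimide, O=C1CCC(=O)N1Br
Why: Electrophilic aromatic bromination directed by the free phenol to its para position (C5 of the acetophenone, the later C6 of unit A), which is also ortho to the 4-benzyloxy group and the only strongly activated free site.

Step 5
Reactants: 9 1-[3,4-bis(benzyloxy)-5-bromo-2-hydroxyphenyl]ethanone
Product: 10 1-[3,4-bis(benzyloxy)-5-bromo-2-(methoxymethoxy)phenyl]ethanone
Conditions: NaH, MOMCl, DMF, 0 °C
Reagents that add atoms: chloromethyl methyl ether, COCCl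
Why: Williamson-type O-alkylation of the sodium phenolate (MOM protection), which blocks flavanone formation and is needed for the nucleophilic epoxidation in step 7.

Step 6
Reactants: 10 1-[3,4-bis(benzyloxy)-5-bromo-2-(methoxymethoxy)phenyl]ethanone; 11 4-(benzyloxy)benzaldehyde
Product: 12 (E)-1-[3,4-bis(benzyloxy)-5-bromo-2-(methoxymethoxy)phenyl]-3-[4-(benzyloxy)phenyl]prop-2-en-1-one
Conditions: KOH, EtOH/THF, rt
Reagents that add atoms: none
Why: Claisen–Schmidt condensation of the methyl ketone with a non-enolisable aldehyde, dehydration of the aldol giving the conjugated (E)-enone.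

Step 7
Reactants: 12 (E)-1-[3,4-bis(benzyloxy)-5-bromo-2-(methoxymethoxy)phenyl]-3-[4-(benzyloxy)phenyl]prop-2-en-1-one
Product: 13 [(2R,3S)-3-[4-(benzyloxy)phenyl]oxiran-2-yl][3,4-bis(benzyloxy)-5-bromo-2-(methoxymethoxy)phenyl]methanone
Conditions: poly-L-leucine, urea·H2O2, DBU, THF, rt
Reagents that add atoms: hydrogen peroxide (as its urea adduct), OO
Why: Juliá–Colonna epoxidation (Weitz–Scheffer-type nucleophilic epoxidation inside the helical polypeptide), in which hydroperoxide should add to one face of the (E)-enone to give the trans (αR,βS) epoxide, both new stereocentres being set by the poly-L-leucine.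

Step 8
Reactants: 13 [(2R,3S)-3-[4-(benzyloxy)phenyl]oxiran-2-yl][3,4-bis(benzyloxy)-5-bromo-2-(methoxymethoxy)phenyl]methanone
Product: 15 (2R,3R)-7,8-bis(benzyloxy)-2-[4-(benzyloxy)phenyl]-6-bromo-3-hydroxychroman-4-one, via phenolic epoxide 14 (not isolated)
Conditions: HCl (3 M in MeOH), THF, 50 °C
Reagents that add atoms: none
Why: Acid-catalysed acetal cleavage followed by 6-endo epoxide opening by the freed phenol at the benzylic carbon with inversion, so that C3 keeps the epoxide configuration and C2 ends trans to it (the thermodynamically preferred 2,3-trans dihydroflavonol, which is also reached if the opening has carbocation character).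

Step 9
Reactants: 15 (2R,3R)-7,8-bis(benzyloxy)-2-[4-(benzyloxy)phenyl]-6-bromo-3-hydroxychroman-4-one
Product: 16 (2R,3R)-7,8-bis(benzyloxy)-2-[4-(benzyloxy)phenyl]-3-hydroxy-6-(4,4,5,5-tetramethyl-1,3,2-dioxaborolan-2-yl)chroman-4-one
Conditions: B2pin2, PdCl2(dppf) (5 mol %), KOAc, 1,4-dioxane, 85 °C
Reagents that add atoms: bis(pinacolato)diboron, CC1(C)OB(OC1(C)C)B1OC(C)(C)C(C)(C)O1
Why: Miyaura borylation of the aryl bromide under weakly basic conditions that the base-sensitive dihydroflavonol and its free 3-OH should tolerate, with no stereocentre touched.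

Step 10
Reactants: 6 (S)-7,8-bis(benzyloxy)-2-[4-(benzyloxy)phenyl]-3-nitro-2H-chromene; 16 (2R,3R)-7,8-bis(benzyloxy)-2-[4-(benzyloxy)phenyl]-3-hydroxy-6-(4,4,5,5-tetramethyl-1,3,2-dioxaborolan-2-yl)chroman-4-one
Product: 17 (2R,3R)-7,8-bis(benzyloxy)-2-[4-(benzyloxy)phenyl]-6-[(2S,3R,4S)-7,8-bis(benzyloxy)-2-[4-(benzyloxy)phenyl]-3-nitrochroman-4-yl]-3-hydroxychroman-4-one
Conditions: [Rh(OH)(cod)]2 (3 mol %), 6 (2 equiv), 1,4-dioxane/H2O 10:1, 50 °C
Reagents that add atoms: none
Why: Rhodium-catalysed conjugate addition of an aryl boronate to a nitroalkene (Hayashi–Miyaura type), in which the aryl–rhodium species should add to C4 on the face anti to the pseudo-axial C2 aryl of 6 (2,4-trans) while the aryl ketone and free OH of 16 stay inert; the C3 configuration formed on protonation of the nitronate is of no consequence.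

Step 11
Reactants: 17 the nitro compound from step 10
Product: 19 (2R,3R)-7,8-bis(benzyloxy)-2-[4-(benzyloxy)phenyl]-6-[(2S,4S)-7,8-bis(benzyloxy)-2-[4-(benzyloxy)phenyl]-3-oxochroman-4-yl]-3-hydroxychroman-4-one, via potassium nitronate 18 (not isolated)
Conditions: K2CO3, MeOH/THF, 0 °C; then KHSO5 (as 2KHSO5·KHSO4·K2SO4), H2O, 0 °C
Reagents that add atoms: potassium peroxymonosulfate, [K+].[O-]S(=O)(=O)OO
Why: Oxidative Nef reaction in which the nitronate carbon is oxidised to the carbonyl with loss of nitrite; C3 becomes trigonal, and the 2,4-trans ketone (C2 aryl equatorial, C4 aryl pseudo-axial away from H5) should also be the thermodynamic isomer, so that a C4 epimer can correct itself through the more acidic C4–H.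

Step 12
Reactants: 19 the diketone from step 11
Product: 20 (2R,3S,4R)-7,8-bis(benzyloxy)-2-[4-(benzyloxy)phenyl]-6-[(2S,3R,4S)-7,8-bis(benzyloxy)-2-[4-(benzyloxy)phenyl]-3-hydroxychroman-4-yl]chroman-3,4-diol
Conditions: NaBH4, THF/MeOH, −20 to 0 °C
Reagents that add atoms: none
Why: Borohydride reduction of both ketones, in which hydride should attack C3 of unit B axially on the face anti to the pseudo-axial C4 aryl to give the equatorial 3-OH (2,3-trans, 3,4-cis), and attack C4 of unit A axially to give the 3,4-trans diol, as is usual for 2,3-trans-dihydroflavonols.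

Step 13
Reactants: 20 the hexabenzyl ether from step 12
Product: 21 (2R,3S,4R)-2-(4-hydroxyphenyl)-6-[(2S,3R,4R)-3,7,8-trihydroxy-2-(4-hydroxyphenyl)chroman-4-yl]chroman-3,4,7,8-tetraol
Conditions: H2 (1 atm), Pd(OH)2/C, THF/MeOH, rt
Reagents that add atoms: none
Why: Catalytic hydrogenolysis of the six aryl benzyl ethers under neutral conditions, stopped at the calculated uptake so that the benzylic C4–OH of unit A and the interflavanyl bond stay intact, with no stereocentre affected.

**Compound list**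

1 | 2,3,4-trihydroxybenzaldehyde | O=Cc1ccc(O)c(O)c1O | starting material
2 | 3,4-bis(benzyloxy)-2-hydroxybenzaldehyde | O=Cc1ccc(OCc2ccccc2)c(OCc2ccccc2)c1O | intermediate
3 | (E)-1-(benzyloxy)-4-(2-nitroethenyl)benzene | [O-][N+](=O)/C=C/c1ccc(OCc2ccccc2)cc1 | starting material
4 | (S)-3,4-bis(benzyloxy)-2-[1-[4-(benzyloxy)phenyl]-2-nitroethoxy]benzaldehyde (oxa-Michael adduct) | O=Cc1ccc(OCc2ccccc2)c(OCc2ccccc2)c1O[C@H](C[N+](=O)[O-])c1ccc(OCc2ccccc2)cc1 | intermediate (not isolated)
5 | (2S)-7,8-bis(benzyloxy)-2-[4-(benzyloxy)phenyl]-3-nitrochroman-4-ol (nitroaldol, mixture of C3/C4 epimers) | OC1c2ccc(OCc3ccccc3)c(OCc3ccccc3)c2O[C@@H](c2ccc(OCc3ccccc3)cc2)C1[N+](=O)[O-] | intermediate (not isolated)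
6 | (S)-7,8-bis(benzyloxy)-2-[4-(benzyloxy)phenyl]-3-nitro-2H-chromene | [O-][N+](=O)C1=Cc2ccc(OCc3ccccc3)c(OCc3ccccc3)c2O[C@H]1c1ccc(OCc2ccccc2)cc1 | intermediate
7 | 1-(2,3,4-trihydroxyphenyl)ethanone (gallacetophenone) | CC(=O)c1ccc(O)c(O)c1O | starting material
8 | 1-[3,4-bis(benzyloxy)-2-hydroxyphenyl]ethanone | CC(=O)c1ccc(OCc2ccccc2)c(OCc2ccccc2)c1O | intermediate
9 | 1-[3,4-bis(benzyloxy)-5-bromo-2-hydroxyphenyl]ethanone | CC(=O)c1cc(Br)c(OCc2ccccc2)c(OCc2ccccc2)c1O | intermediate
10 | 1-[3,4-bis(benzyloxy)-5-bromo-2-(methoxymethoxy)phenyl]ethanone | CC(=O)c1cc(Br)c(OCc2ccccc2)c(OCc2ccccc2)c1OCOC | intermediate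
11 | 4-(benzyloxy)benzaldehyde | O=Cc1ccc(OCc2ccccc2)cc1 | starting material
12 | (E)-1-[3,4-bis(benzyloxy)-5-bromo-2-(methoxymethoxy)phenyl]-3-[4-(benzyloxy)phenyl]prop-2-en-1-one | O=C(/C=C/c1ccc(OCc2ccccc2)cc1)c1cc(Br)c(OCc2ccccc2)c(OCc2ccccc2)c1OCOC | intermediate
13 | [(2R,3S)-3-[4-(benzyloxy)phenyl]oxiran-2-yl][3,4-bis(benzyloxy)-5-bromo-2-(methoxymethoxy)phenyl]methanone | O=C([C@@H]1O[C@H]1c1ccc(OCc2ccccc2)cc1)c1cc(Br)c(OCc2ccccc2)c(OCc2ccccc2)c1OCOC | intermediate
14 | [(2R,3S)-3-[4-(benzyloxy)phenyl]oxiran-2-yl][3,4-bis(benzyloxy)-5-bromo-2-hydroxyphenyl]methanone | O=C([C@@H]1O[C@H]1c1ccc(OCc2ccccc2)cc1)c1cc(Br)c(OCc2ccccc2)c(OCc2ccccc2)c1O | intermediate (not isolated)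
15 | (2R,3R)-7,8-bis(benzyloxy)-2-[4-(benzyloxy)phenyl]-6-bromo-3-hydroxychroman-4-one | c1ccccc1COc1ccc([C@H]2Oc3c(cc(Br)c(OCc4ccccc4)c3OCc3ccccc3)C(=O)[C@@H]2O)cc1 | intermediate
16 | (2R,3R)-7,8-bis(benzyloxy)-2-[4-(benzyloxy)phenyl]-3-hydroxy-6-(4,4,5,5-tetramethyl-1,3,2-dioxaborolan-2-yl)chroman-4-one | c1ccccc1COc1ccc([C@H]2Oc3c(cc(B4OC(C)(C)C(C)(C)O4)c(OCc4ccccc4)c3OCc3ccccc3)C(=O)[C@@H]2O)cc1 | intermediate
17 | (2R,3R)-7,8-bis(benzyloxy)-2-[4-(benzyloxy)phenyl]-6-[(2S,3R,4S)-7,8-bis(benzyloxy)-2-[4-(benzyloxy)phenyl]-3-nitrochroman-4-yl]-3-hydroxychroman-4-one | c1ccccc1COc1ccc([C@H]2Oc3c(cc([C@@H]4c5ccc(OCc6ccccc6)c(OCc6ccccc6)c5O[C@@H](c5ccc(OCc6ccccc6)cc5)[C@@H]4[N+](=O)[O-])c(OCc4ccccc4)c3OCc3ccccc3)C(=O)[C@@H]2O)cc1 | intermediate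
18 | potassium nitronate of 17 (C3 of unit B trigonal) | c1ccccc1COc1ccc([C@H]2Oc3c(cc([C@@H]4c5ccc(OCc6ccccc6)c(OCc6ccccc6)c5O[C@@H](c5ccc(OCc6ccccc6)cc5)C4=[N+]([O-])[O-])c(OCc4ccccc4)c3OCc3ccccc3)C(=O)[C@@H]2O)cc1.[K+] | intermediate (not isolated)
19 | (2R,3R)-7,8-bis(benzyloxy)-2-[4-(benzyloxy)phenyl]-6-[(2S,4S)-7,8-bis(benzyloxy)-2-[4-(benzyloxy)phenyl]-3-oxochroman-4-yl]-3-hydroxychroman-4-one | c1ccccc1COc1ccc([C@H]2Oc3c(cc([C@@H]4c5ccc(OCc6ccccc6)c(OCc6ccccc6)c5O[C@@H](c5ccc(OCc6ccccc6)cc5)C4=O)c(OCc4ccccc4)c3OCc3ccccc3)C(=O)[C@@H]2O)cc1 | intermediate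
20 | (2R,3S,4R)-7,8-bis(benzyloxy)-2-[4-(benzyloxy)phenyl]-6-[(2S,3R,4S)-7,8-bis(benzyloxy)-2-[4-(benzyloxy)phenyl]-3-hydroxychroman-4-yl]chroman-3,4-diol (hexa-O-benzyl ether of 21) | c1ccccc1COc1ccc([C@H]2Oc3c(cc([C@@H]4c5ccc(OCc6ccccc6)c(OCc6ccccc6)c5O[C@@H](c5ccc(OCc6ccccc6)cc5)[C@@H]4O)c(OCc4ccccc4)c3OCc3ccccc3)[C@@H](O)[C@@H]2O)cc1 | intermediate
21 | (2R,3S,4R)-2-(4-hydroxyphenyl)-6-[(2S,3R,4R)-3,7,8-trihydroxy-2-(4-hydroxyphenyl)chroman-4-yl]chroman-3,4,7,8-tetraol | Oc1ccc([C@H]2Oc3c(cc([C@@H]4c5ccc(O)c(O)c5O[C@@H](c5ccc(O)cc5)[C@@H]4O)c(O)c3O)[C@@H](O)[C@@H]2O)cc1 | target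

**Totals and risks**

Total step count: 13. Longest linear sequence: 11 steps (steps 3 to 13).

Most likely to fail, in this order:

Step 11. The basic nitronate may open by E1cB cleavage of the C2–O1 bond, the product ketone may enolise towards C2 and C4, and the dihydroflavonol ring of unit A may open under base; the peroxide may also damage the electron-rich rings. Fallback: a reductive Nef reaction without a pre-formed nitronate, setting out from 17 and coming back at 19. Aqueous TiCl3 buffered with NH4OAc (THF/H2O, rt) should reduce 17 to the oxime F7 and on to the N-unsubstituted imine F8, which is hydrolysed in the same flask to 19.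

Step 10. The hindered, electron-rich aryl boronate may lose boron by protonolysis faster than the aryl–rhodium species adds to the trisubstituted nitroalkene. Fallback: a stoichiometric aryl-magnesium conjugate addition with the ketone of unit A taken out first, setting out from 15 and 6 and coming back at 21. 15 is reduced (NaBH4, THF/MeOH) to the 2,3-trans-3,4-trans bromo diol F1. NaH and BnBr give its 3,4-bis(benzyl ether) F2. Bromine–magnesium exchange (iPrMgCl·LiCl, THF, 0 °C) gives the aryl magnesium chloride F3, which adds to 6 at −78 °C anti to the C2 aryl to give the chloromagnesium nitronate F4. Buffered KHSO5 in the same flask gives the chroman-3-one F5, NaBH4 gives the alcohol F6, and hydrogenolysis as in step 13 removes eight benzyl groups to give 21.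

Step 13. Once the benzyl ethers are gone, the benzylic C4–OH of unit A may be cleaved by over-reduction. Fallback: a changed order of events, setting out from 19 and coming back at 21. Hydrogenolysis of 19 (H2, Pd(OH)2/C), which has no benzylic alcohol, gives the hexaphenolic diketone F9, and NaBH4 in EtOH at 0 °C then reduces both ketones to give 21.

Further compounds

F1 | step 10 | (2R,3S,4R)-7,8-bis(benzyloxy)-2-[4-(benzyloxy)phenyl]-6-bromochroman-3,4-diol | c1ccccc1COc1ccc([C@H]2Oc3c(cc(Br)c(OCc4ccccc4)c3OCc3ccccc3)[C@@H](O)[C@@H]2O)cc1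
F2 | step 10 | 3,4-bis(benzyl ether) of F1 | c1ccccc1COc1ccc([C@H]2Oc3c(cc(Br)c(OCc4ccccc4)c3OCc3ccccc3)[C@@H](OCc3ccccc3)[C@@H]2OCc2ccccc2)cc1
F3 | step 10 | aryl magnesium chloride from F2 | c1ccccc1COc1ccc([C@H]2Oc3c(cc([Mg]Cl)c(OCc4ccccc4)c3OCc3ccccc3)[C@@H](OCc3ccccc3)[C@@H]2OCc2ccccc2)cc1
F4 | step 10 | chloromagnesium nitronate from F3 and 6 | c1ccccc1COc1ccc([C@H]2Oc3c(cc([C@@H]4c5ccc(OCc6ccccc6)c(OCc6ccccc6)c5O[C@@H](c5ccc(OCc6ccccc6)cc5)C4=[N+]([O-])[O-])c(OCc4ccccc4)c3OCc3ccccc3)[C@@H](OCc3ccccc3)[C@@H]2OCc2ccccc2)cc1.Cl[Mg+]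
F5 | step 10 | chroman-3-one with unit A as octa-O-benzyl flavan-3,4-diol | c1ccccc1COc1ccc([C@H]2Oc3c(cc([C@@H]4c5ccc(OCc6ccccc6)c(OCc6ccccc6)c5O[C@@H](c5ccc(OCc6ccccc6)cc5)C4=O)c(OCc4ccccc4)c3OCc3ccccc3)[C@@H](OCc3ccccc3)[C@@H]2OCc2ccccc2)cc1
F6 | step 10 | octa-O-benzyl ether of 21 with free 3-OH in unit B | c1ccccc1COc1ccc([C@H]2Oc3c(cc([C@@H]4c5ccc(OCc6ccccc6)c(OCc6ccccc6)c5O[C@@H](c5ccc(OCc6ccccc6)cc5)[C@@H]4O)c(OCc4ccccc4)c3OCc3ccccc3)[C@@H](OCc3ccccc3)[C@@H]2OCc2ccccc2)cc1
F7 | step 11 | oxime of 19 at C3 of unit B | c1ccccc1COc1ccc([C@H]2Oc3c(cc([C@@H]4c5ccc(OCc6ccccc6)c(OCc6ccccc6)c5O[C@@H](c5ccc(OCc6ccccc6)cc5)C4=NO)c(OCc4ccccc4)c3OCc3ccccc3)C(=O)[C@@H]2O)cc1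
F8 | step 11 | N-unsubstituted imine of 19 at C3 of unit B | c1ccccc1COc1ccc([C@H]2Oc3c(cc([C@@H]4c5ccc(OCc6ccccc6)c(OCc6ccccc6)c5O[C@@H](c5ccc(OCc6ccccc6)cc5)C4=N)c(OCc4ccccc4)c3OCc3ccccc3)C(=O)[C@@H]2O)cc1
F9 | step 13 | hexaphenolic diketone (19 without its six benzyl groups) | Oc1ccc([C@H]2Oc3c(cc([C@@H]4c5ccc(O)c(O)c5O[C@@H](c5ccc(O)cc5)C4=O)c(O)c3O)C(=O)[C@@H]2O)cc1
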